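**Retrosynthetic overview**
- The only ring, the 4-pyranone, is formed last. The target is achiral, so no stereocontrol is needed.
- Key disconnection: the ring O–C(alkyl) bond. The ester carbonyl oxygen of an open-chain methyl 3,5-dioxo ester closes onto C5 with loss of water, and the ester OMe is kept as the ring methoxy group.
- Side-chain acetate C–O bond: acetylation of a primary alcohol.
- C4–C5 of the triketide: γ-acylation of the dianion of methyl 2-methyl-3-oxopentanoate with 12-dodecanolide. This brings in all skeletal carbons and the free OH in one operation.

Assumption: the target has no stereocentre, so there is no enantiomer to select. Compound 1 is used as the racemate and 4–6 as diastereomer/tautomer mixtures, because C2 and C4 become sp2 in 7.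

**Step 1**
Reactants: 1 methyl 2-methyl-3-oxopentanoate; 2 oxacyclotridecan-2-one (12-dodecanolide)
Product: 4 methyl 16-hydroxy-2,4-dimethyl-3,5-dioxohexadecanoate, via dilithium dienolate 3 (not isolated)
Conditions: 1 (2.2 equiv), LiN(iPr)2 (4.5 equiv), THF, −78 → 0 °C; then 2 (1.0 equiv), 0 °C → rt; 1 M HCl
Reagents that add atoms: none
Why: Claisen-type γ-acylation of a β-keto ester dianion (Weiler dianion chemistry), in which the more basic C4 carbanion of 3 opens the lactone to release the primary alkoxide, the second equivalent of 3 deprotonates the new 1,3-diketone so no over-addition occurs, and the C2/C4 stereocentres form as an inconsequential mixture.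

**Step 2**
Reactants: 4 methyl 16-hydroxy-2,4-dimethyl-3,5-dioxohexadecanoate
Product: 5 methyl 16-acetoxy-2,4-dimethyl-3,5-dioxohexadecanoate
Conditions: Ac2O (1.2 equiv), pyridine (2 equiv), 4-(dimethylamino)pyridine (2 mol %), CH2Cl2, 0 °C
Reagents that add atoms: acetic anhydride, CC(=O)OC(C)=O
Why: Nucleophile-catalysed acyl transfer (Steglich-type acetylation), in which the primary alcohol far outcompetes the largely non-enolised 2-methyl-1,3-dicarbonyl units because pyridine is too weak to form enolates, and any trace enol acetate passes its acetyl group to remaining alcohol or hydrolyses on work-up.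

**Step 3**
Reactants: 5 methyl 16-acetoxy-2,4-dimethyl-3,5-dioxohexadecanoate
Product: 7 11-(6-methoxy-3,5-dimethyl-4-oxo-4H-pyran-2-yl)undecyl acetate, via enoxyphosphonium triflate 6 (not isolated)
Conditions: Ph3PO (3.0 equiv), Tf2O (1.5 equiv), CH2Cl2, 0 °C, 15 min; then 5; iPr2NEt (3.5 equiv, slow addition), 0 °C → rt
Reagents that add atoms: none
Why: Proposed new method: phosphonium-anhydride cyclodehydration of a 3,5-dioxo methyl ester in which the ester carbonyl oxygen, not a ketone enol, closes the ring: iPr2NEt enolises the most acidic C4–H, the oxophilic reagent (Ph3P+)2O 2 TfO− phosphonylates the less hindered, more electron-rich terminal oxygen O5 (O3 sits between two methyl-branched carbons) to give the vinylogous acyloxyphosphonium 6, and since triflate is non-nucleophilic the only nucleophile in reach is the oxygen of the C1–C3 β-keto ester enolate, which adds 6-endo-trig to C5 and expels Ph3PO (addition–elimination); C1 never becomes tetrahedral, so OMe cannot leave as methanol (the competing lactonisation to the 4-hydroxy-2-pyrone needs DBU and heat); activation at O1 would converge on 7 by attack of O5 on C1, activation at O3 has no ring-closing partner and reverts by phosphoryl exchange or on work-up, and elimination to an allenone would still close to 7 by oxa-Michael addition; closest known reaction types are the Ph3P/CCl4 (Appel-type) cyclodehydration of 1,3,5-triketones to γ-pyrones and Hendrickson-reagent dehydrative heterocyclisations; no stereocentre is formed.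

**Compound list**
1 | methyl 2-methyl-3-oxopentanoate (racemic) | CCC(=O)C(C)C(=O)OC | starting material
2 | oxacyclotridecan-2-one (12-dodecanolide, 13-membered lactone) | O=C1CCCCCCCCCCCO1 | starting material
3 | dilithium 1-methoxy-2-methylpenta-1,3-diene-1,3-diolate (dianion of 1, not isolated) | [Li+].[Li+].CC=C([O-])C(C)=C([O-])OC | intermediate
4 | methyl 16-hydroxy-2,4-dimethyl-3,5-dioxohexadecanoate (diastereomer/tautomer mixture) | COC(=O)C(C)C(=O)C(C)C(=O)CCCCCCCCCCCO | intermediate
5 | methyl 16-acetoxy-2,4-dimethyl-3,5-dioxohexadecanoate (diastereomer/tautomer mixture) | COC(=O)C(C)C(=O)C(C)C(=O)CCCCCCCCCCCOC(C)=O | intermediate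
6 | [16-acetoxy-1-methoxy-2,4-dimethyl-1,3-dioxohexadec-4-en-5-yl]oxy(triphenyl)phosphonium triflate (E/Z mixture, not isolated) | COC(=O)C(C)C(=O)C(C)=C(CCCCCCCCCCCOC(C)=O)O[P+](c1ccccc1)(c1ccccc1)c1ccccc1.[O-]S(=O)(=O)C(F)(F)F | intermediate
7 | 11-(6-methoxy-3,5-dimethyl-4-oxo-4H-pyran-2-yl)undecyl acetate (achiral) | COc1oc(CCCCCCCCCCCOC(C)=O)c(C)c(=O)c1C | target

**Totals**
Total step count: 3. Longest linear sequence: 3.

**Steps most likely to fail**

1. Step 3, the new cyclodehydration. The risks are activation at the wrong oxygen and competing lactonisation. The fallback uses known chemistry, sets out from 5 and comes back at 7.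
   - Heating 5 with 1,8-diazabicyclo[5.4.0]undec-7-ene in toluene at 80 °C closes the lactone. The C5 enolate oxygen attacks the ester and methanol is lost, giving 11-(4-hydroxy-3,5-dimethyl-2-oxo-2H-pyran-6-yl)undecyl acetate F1.
   - Neutral F1 is then treated with methyl trifluoromethanesulfonate (or methyl fluorosulfonate) in CH2Cl2 at rt. This methylates the more nucleophilic lactone carbonyl oxygen, and NaHCO3 work-up releases 7.
   - This is the established lactonise-then-methylate sequence for 3,5-dimethyl-4-hydroxy-2-pyrones. It costs one extra step.

2. Step 1. The hindered secondary carbanion may enolise the sluggish macrolactone instead of acylating it. The fallback replaces acylation by aldol addition plus oxidation, sets out from 2 and comes back at 5.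
   - iBu2AlH (1.05 equiv, CH2Cl2, −78 °C) half-reduces 2 to 12-hydroxydodecanal F2.
   - Excess dianion 3 adds to the aldehyde at −78 °C to give methyl 5,16-dihydroxy-2,4-dimethyl-3-oxohexadecanoate F3.
   - AcCl with 2,4,6-collidine at −78 °C acetylates only the primary alcohol, giving methyl 16-acetoxy-5-hydroxy-2,4-dimethyl-3-oxohexadecanoate F4.
   - Dess–Martin periodinane oxidises the C5 carbinol of F4 to give 5.

3. Step 2. The risks are enol O-acetylation and base-induced side reactions of the triketide. The fallback activates the alcohol instead of the acyl donor, sets out from 4 and comes back at 5.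
   - It is a Mitsunobu esterification with AcOH (3 equiv), PPh3 and diisopropyl azodicarboxylate in THF at 0 °C.
   - Acetate displaces the primary alkoxyphosphonium by SN2. No acylating agent is present, so the enols cannot be acetylated, and the excess AcOH keeps the triketide protonated.
   - No compound outside the list is made (entry F0).

**Further compounds**
F1 | step 3 | 11-(4-hydroxy-3,5-dimethyl-2-oxo-2H-pyran-6-yl)undecyl acetate | CC(=O)OCCCCCCCCCCCc1oc(=O)c(C)c(O)c1C
F2 | step 1 | 12-hydroxydodecanal | O=CCCCCCCCCCCCO
F3 | step 1 | methyl 5,16-dihydroxy-2,4-dimethyl-3-oxohexadecanoate (diastereomer mixture) | COC(=O)C(C)C(=O)C(C)C(O)CCCCCCCCCCCO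
F4 | step 1 | methyl 16-acetoxy-5-hydroxy-2,4-dimethyl-3-oxohexadecanoate (diastereomer mixture) | COC(=O)C(C)C(=O)C(C)C(O)CCCCCCCCCCCOC(C)=O
F0 | step 2 | none | none
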